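## Structural features

Stenophyllol B is a resveratrol trimer with six benzene rings: three 4-hydroxyphenyl rings (A on indane C1, E on the methine Cm, F on furan C2) and three resorcinol rings (B fused in the indane, C on Cm, D fused in the dihydrobenzofuran). Ring B and C1–C3 form the indane; C2 carries ring D, C3 is bonded to Cm, Cm sits on ring C, and ring C is joined through furan C3 to ring D. C2, C3, Cm, two carbons of ring C, furan C3 and two carbons of ring D therefore close an eight-membered carbocycle that shares the C2–C3 bond with the cyclopentane. The six stereocentres form a chain: C1 (S), C2 (S), C3 (R), Cm (R), furan C3 (R), furan C2 (R). The indane is all-trans, the dihydrofuran is trans, and the hydrogens on C3 and Cm are anti. Fragile points are the eight free phenols, the benzylic aryl ether at furan C2 (it ionises in acid) and the electron-rich rings. The real difficulty is the eight-membered ring with four stereocentres on it, and within it the hydrogen on C3: a simple model of the tub places it on the same side of the indane plane as the fold made by rings C and D, where an external reagent reaches poorly. The key step uses the fact that the shared C2–C3 bond is flanked by ring B (C1 and C3 are ortho substituents of ring B) and by ring D. With C1 and C3 as ketones, C2 is an activated CH2 between ring D and the C1 carbonyl, and the five- and eight-membered rings are the two halves of one eleven-membered ring through rings B, C and D.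

## Logic of the disconnections

35 from 34. Only the eight aryl O–CH3 bonds are cut. Methyl ethers survive every organometallic, acid and base step and come with the starting materials. The price is a last step with a strong Lewis acid, which the trans-dihydrofuran must tolerate.

34 from 32 and 33. The bond between C1 and ring A is cut. C1 lies ortho and para to the two oxygens of ring B, so it can be a stabilised cation, and bringing ring A in last lets C1 serve as a carbonyl until then. The forward step must trap the cation from the face away from ring D and faster than any ring of the molecule itself.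

32 from 31, 31 from 29, 29 from 28. The C–H bonds at C1, then at C3 and C2, are removed, which returns the indane to the indenone. C1 remains the handle that sets its neighbours. The demand is that the hydrogen at C3 enters on the face covered by rings C and D; it is therefore taken from C1 of 29 by an internal shift, and the configuration of 29 has to be set by the reagent.

28 from 26. The C2–C3 double bond is cut, which opens both carbocycles into one eleven-membered ring with no stereocentre to control beyond those of the furan. The forward step needs the right enolate to meet the right carbonyl, and 26 must see neither acid nor base before it is cyclic.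

26 from 25, 25 from 23. The C1–C2 bond is cut in its alcohol form. Ring closure is left to a carbonyl addition that tolerates the ketone and the acidic methine, and oxidation then unveils the second ketone under neutral conditions. The demand is a benzylic organometallic that adds to the aldehyde only, at high dilution.

23 from 22, 22 from 21. These are adjustments of the two benzylic carbons. They stay distinguishable because one is carried at the aldehyde level (acetal) and the other at the alcohol level (silyl ether).

21 from 20 and 14. The bond between Cm and ring C is cut, the most convergent cut available. It asks for an enolate coupling at a doubly ortho-substituted carbon, with no second halide and no other acidic C–H in either partner.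

20 from 18, 17, 16, 15 and 9. The ring B piece is cut at the carbonyl–CH2 bond and at the formyl–arene bond. The symmetry of 15 makes the formylation site unambiguous.

14 from 13, 11 and 10. The furan C2–C3 bond is cut, so that both furan centres arise in one catalytic asymmetric step; 13 and 14 differ only at furan C2. The demand is that 10 holds the ether CH2 five atoms from the carbene carbon with no competing C–H bond.

10 from 8 and 9; 8 from 7; 7 from 6; 6 from 3 and 4; 3 from 2; 2 from 1. An O–benzyl bond, one O–methyl bond, the diaryl ketone C–C bond and a C–Br bond are cut. The symmetry of 1 makes the two positions next to its CH2OH equivalent, and the ketone of 7 singles out the one methoxy group that must become the furan oxygen.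

## Other disconnections considered

Alternative 1: The cut removes ring B altogether: the three bonds that join two alkyne units to a third are broken, which also opens the cyclopentane. Forward, the diyne A1, which already holds C1, C2 and C3 as an open-chain stereotriad, would be cyclotrimerised with ethoxyethyne A2 on a cationic rhodium–bisphosphine catalyst to give the indane A3.
- In its favour: ring B and the five-membered ring form in one step, the ynol ethers place both oxygens of ring B, and the three indane centres are fixed before any ring exists. The inner hydrogen at C3 is then no issue, and on this point the alternative is better than the chosen plan, which has to relay that hydrogen in steps 20 and 21.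
- Against it here: A1 needs three contiguous centres set in an open chain beside two propargylic, benzylic C–H bonds that can drift to allenes. The regiochemistry of A2 must place the second ethoxy group meta to the first. After A3 the dihydrofuran, ring C, Cm and the eight-membered ring are all still missing, so that ring would have to be closed end to end.
- Comparison: the alternative front-loads stereocontrol and back-loads ring strain; the chosen plan does the reverse. Step counts should be similar, and the final ether cleavage is equal in both.

Alternative 2: The cut is the bond between furan C3 and ring D, made by a 1,2-aryl shift. Forward, the flavanone A4 is treated with a hypervalent iodine diacetate, an orthoformate and acid: the enol ether is iodinated at C3 and the oxygenated arene migrates from C4 to C3, contracting the pyranone to the trans-dihydrobenzofuran ester A5.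
- In its favour: it is short and robust, the flavanone can be had as one enantiomer, C2 is carried through untouched and C3 settles trans next to the ester. For the bare dihydrofuran it is shorter than steps 1–9, and on that count better.
- Against it here: in A5 furan C3 carries a carboxylate where the target has ring C, and the ring D position that must hold the benzylic carbon is an ether oxygen. Exchanging the ester for a functionalised dimethoxyphenyl ring means a decarboxylative arylation at a carbon β to an aryloxy leaving group, with ring opening as the threat, and the benzyloxy group must become a sulfonate and then carbon.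
- Comparison: these repairs should cost more than the contraction saves. The chosen plan forms the same furan bond by carbene insertion with ring C and the benzylic carbon already in place; both end at the same thermodynamic trans arrangement, so on stereochemical outcome they are equal.

Alternative 3: The cut takes out ring C: its bonds to Cm and to furan C3 are broken, leaving a six-membered β-keto ester. Forward, the enolate of A6 adds to the aryne A7 at the carbon remote from the methoxy group, the aryl anion closes onto the ketone and the cyclobutoxide fragments, which inserts two arene carbons and gives the eight-membered keto ester A8.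
- In its favour: like the chosen plan it never closes an eight-membered ring end to end (equal on this point). Ring C arrives in one step with its methoxy groups placed by the polarisation of the aryne. The indane centres are settled beforehand in a rigid tetralone where C3 is enolisable, which is better than the chosen plan for that centre.
- Against it here: A6, as one enantiomer with three centres, is at least as long to make as 26, and the insertion must work on a hindered, fully substituted enolate. A8 still lacks rings E and F and the dihydrofuran, so Cm and both furan centres must be set late, relative to the indane and without a reliable handle, whereas the chosen plan carries the furan in from 14.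
- Comparison: in step count A8 stands about where 28 stands, but with more stereochemical work ahead.

Key step: step 19

Remark 1: In names, C1–C3 are the indane carbons (C1 bears ring A, C2 ring D), Cm is the methine bearing ring E, and furan C2 and C3 bear rings F and C.
Remark 2: Cm is enolisable from 21 to 28; 21–25 are carried as both epimers (no descriptor in their SMILES), 26 is drawn as one epimer, and the centre is settled by equilibration in step 19.
Remark 3: For the chiral catalysts of steps 8 and 20 the antipode that leads to the configuration drawn is to be used; which one that is must be fixed in a first run.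

## Route

Step 1
Reactants: 1 3,5-dimethoxybenzyl alcohol
Product: 2 (2-bromo-3,5-dimethoxyphenyl)methanol
Conditions: NBS, CH2Cl2, 0 °C
Reagents that add atoms: N-bromosuccinimide, BrN1C(=O)CCC1=O
Why: Electrophilic aromatic bromination; the position between CH2OH and OMe is para to the other OMe and less crowded than the position between the two OMe groups, and the two such positions are equivalent.

Step 2
Reactants: 2 (2-bromo-3,5-dimethoxyphenyl)methanol
Product: 3 [(2-bromo-3,5-dimethoxyphenyl)methoxy](tert-butyl)diphenylsilane
Conditions: TBDPSCl, imidazole, DMF, 25 °C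
Reagents that add atoms: tert-butyl(chloro)diphenylsilane, CC(C)(C)[Si](Cl)(c1ccccc1)c1ccccc1
Why: Silyl ether formation; this silyl group is chosen because it has to survive n-BuLi, MgI2, hydrazine, TFA and NaOtBu.

Step 3
Reactants: 3 silyl ether; 4 2-bromo-3,5-dimethoxybenzaldehyde
Product: 6 (2-bromo-3,5-dimethoxyphenyl)[2-({[tert-butyl(diphenyl)silyl]oxy}methyl)-4,6-dimethoxyphenyl]methanol (racemic), via aryllithium 5 (not isolated)
Conditions: n-BuLi, THF, −78 °C; then 4, −78 → −40 °C; NH4Cl aq
Reagents that add atoms: none
Why: Bromine–lithium exchange followed by 1,2-addition to the aldehyde; at −78 °C addition to C=O should be much faster than exchange with the bromide of 4. The carbinol centre is removed in step 4.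

Step 4
Reactants: 6 diaryl carbinol
Product: 7 (2-bromo-3,5-dimethoxyphenyl)[2-({[tert-butyl(diphenyl)silyl]oxy}methyl)-4,6-dimethoxyphenyl]methanone
Conditions: Dess–Martin periodinane, NaHCO3, CH2Cl2, 25 °C
Reagents that add atoms: none
Why: Dess–Martin oxidation of a diaryl carbinol; nothing else in 6 is oxidisable.

Step 5
Reactants: 7 benzophenone
Product: 8 (2-bromo-3,5-dimethoxyphenyl)[2-({[tert-butyl(diphenyl)silyl]oxy}methyl)-6-hydroxy-4-methoxyphenyl]methanone
Conditions: MgI2·OEt2 (3 equiv), toluene, 80 °C; then 1 M HCl
Reagents that add atoms: none
Why: Chelation-controlled ether cleavage: magnesium held by the ketone activates only the OMe ortho to the carbonyl on ring D (ring C has none), and iodide removes the methyl group by SN2.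

Step 6
Reactants: 8 phenol; 9 4-methoxybenzyl chloride
Product: 10 (2-bromo-3,5-dimethoxyphenyl){2-({[tert-butyl(diphenyl)silyl]oxy}methyl)-4-methoxy-6-[(4-methoxybenzyl)oxy]phenyl}methanone
Conditions: K2CO3, NaI (cat.), DMF, 60 °C
Reagents that add atoms: none
Why: Williamson etherification; the benzyl group brings ring F together with the CH2 whose C–H bond is used in step 8.

Step 7
Reactants: 10 benzyl ether ketone
Product: 11 hydrazone of 10 (E/Z mixture)
Conditions: N2H4·H2O (10 equiv), AcOH (cat.), n-BuOH, 110 °C, sealed tube
Reagents that add atoms: hydrazine (as hydrate), NN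
Why: Hydrazone formation; the ketone carries three ortho substituents, so forcing, acid-catalysed conditions are planned.

Step 8
Reactants: 11 hydrazone
Product: 13 tert-butyl{[(2S,3S)-3-(2-bromo-3,5-dimethoxyphenyl)-6-methoxy-2-(4-methoxyphenyl)-2,3-dihydro-1-benzofuran-4-yl]methoxy}diphenylsilane (cis), via diaryldiazomethane 12 (not isolated)
Conditions: MnO2, CH2Cl2, 0 °C, filter; then Rh2(PTAD)4 (1 mol %, antipode chosen for the (2S,3S) product), CH2Cl2, −20 → 25 °C
Reagents that add atoms: none
Why: Oxidation to the diazo compound, then insertion of the dirhodium donor/donor carbene into the ether C–H bond five atoms away, a known route to cis-2,3-diaryl-dihydrobenzofurans. The chiral carboxylate ligands choose between the two enantiotopic C–H bonds and so set furan C3 (S) and C2 in one event.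

Step 9
Reactants: 13 cis-dihydrobenzofuran
Product: 14 tert-butyl{[(2R,3S)-3-(2-bromo-3,5-dimethoxyphenyl)-6-methoxy-2-(4-methoxyphenyl)-2,3-dihydro-1-benzofuran-4-yl]methoxy}diphenylsilane (trans)
Conditions: TFA (5 equiv), CH2Cl2, 0 °C
Reagents that add atoms: none
Why: Acid-mediated epimerisation at furan C2: the C2–O bond ionises to the 4-methoxybenzylic cation, which recloses to the more stable trans isomer. Furan C3 is not touched, so the enantiomeric purity set in step 8 is kept.

Step 10
Reactants: 15 methyl 3,5-dimethoxybenzoate
Product: 16 methyl 2-formyl-3,5-dimethoxybenzoate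
Conditions: POCl3, DMF, 90 °C; then NaOAc aq
Reagents that add atoms: N,N-dimethylformamide, CN(C)C=O; water, O
Why: Vilsmeier–Haack formylation; the position between the ester and an OMe is para to the other OMe, and the two such positions are equivalent.

Step 11
Reactants: 16 aldehyde ester
Product: 17 methyl 2-(dimethoxymethyl)-3,5-dimethoxybenzoate
Conditions: HC(OMe)3 (neat), TsOH·H2O (cat.), 50 °C
Reagents that add atoms: trimethyl orthoformate, COC(OC)OC
Why: Acetal formation; it protects the future C1 carbon through the organomagnesium and palladium steps.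

Step 12
Reactants: 17 acetal ester
Product: 18 2-(dimethoxymethyl)-N,3,5-trimethoxy-N-methylbenzamide
Conditions: MeNH(OMe)·HCl, iPrMgCl, THF, −20 °C
Reagents that add atoms: N,O-dimethylhydroxylamine hydrochloride, CNOC.Cl
Why: Aminolysis of the ester by the magnesium amide gives the Weinreb amide, which allows a clean single addition in step 13.

Step 13
Reactants: 18 Weinreb amide; 9 4-methoxybenzyl chloride
Product: 20 1-[2-(dimethoxymethyl)-3,5-dimethoxyphenyl]-2-(4-methoxyphenyl)ethan-1-one, via 4-methoxybenzylmagnesium chloride 19 (not isolated)
Conditions: 9, Mg, THF, 0 °C; then 18, −20 → 0 °C; NH4Cl aq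
Reagents that add atoms: none
Why: Weinreb ketone synthesis; the chelated tetrahedral intermediate collapses only on work-up, so the benzyl ketone should form without over-addition.

Step 14
Reactants: 20 benzyl ketone; 14 aryl bromide
Product: 21 2-{2-[(2R,3R)-4-({[tert-butyl(diphenyl)silyl]oxy}methyl)-6-methoxy-2-(4-methoxyphenyl)-2,3-dihydro-1-benzofuran-3-yl]-4,6-dimethoxyphenyl}-1-[2-(dimethoxymethyl)-3,5-dimethoxyphenyl]-2-(4-methoxyphenyl)ethan-1-one (both epimers at Cm)
Conditions: Pd2(dba)3 (2.5 mol %), XPhos (6 mol %), NaOtBu (2.2 equiv), toluene, 80 °C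
Reagents that add atoms: none
Why: Palladium-catalysed α-arylation of the ketone enolate with the aryl bromide; a bulky biarylphosphine is chosen for the doubly ortho-substituted bromide. The product sits as its enolate until work-up, so Cm forms without control.

Step 15
Reactants: 21 coupled ketone
Product: 22 2-[2-{2-[(2R,3R)-4-(hydroxymethyl)-6-methoxy-2-(4-methoxyphenyl)-2,3-dihydro-1-benzofuran-3-yl]-4,6-dimethoxyphenyl}-2-(4-methoxyphenyl)acetyl]-4,6-dimethoxybenzaldehyde (both epimers at Cm)
Conditions: TBAF, THF, 0 °C; then 1 M HCl, THF/H2O, 25 °C
Reagents that add atoms: water, O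
Why: Fluoride cleaves the silyl ether and dilute acid hydrolyses the acetal; the two benzylic carbons are now told apart by oxidation level.

Step 16
Reactants: 22 aldehyde alcohol
Product: 23 bromomethyl analogue of 22 (CH2OH replaced by CH2Br)
Conditions: PBr3 (0.4 equiv), CH2Cl2, −10 °C
Reagents that add atoms: phosphorus tribromide, BrP(Br)Br
Why: Conversion of the primary benzylic alcohol into the bromide; aldehyde and ketone should be inert to PBr3 at this temperature.

Step 17
Reactants: 23 benzylic bromide aldehyde
Product: 25 eleven-membered ketol (CH2 of ring D joined to a CH(OH) on ring B; both epimers at the carbinol and at Cm; may rest as its cyclic hemiketal), via benzylchromium dichloride 24 (not isolated)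
Conditions: CrCl2 (6 equiv), THF, 25 °C, slow addition of 23 (final 2 mM); then H2O
Reagents that add atoms: none
Why: Nozaki–Hiyama benzylation: divalent chromium inserts into the C–Br bond and the benzylchromium adds to the aldehyde but not to the ketone or the acidic methine. The ring formed is a [2.2.1]orthocyclophane with six arene carbons among its eleven members, so strain should be low; high dilution holds back dimerisation.

Step 18
Reactants: 25 ketol
Product: 26 eleven-membered diketone (ring B 1,2-diacyl; one carbonyl next to CH2–ring D, the other next to Cm; drawn with Cm (R), furan (2R,3R))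
Conditions: Dess–Martin periodinane, NaHCO3, CH2Cl2, 0 → 25 °C
Reagents that add atoms: none
Why: Dess–Martin oxidation under buffered, non-enolising conditions should deliver the 1,2-diacylarene without starting the aldol.

Step 19
Reactants: 26 eleven-membered diketone
Product: 28 indenone with both carbocycles closed (ring D on C2, Cm on C3; Cm (S), furan (2R,3R)), via aldol adduct 27 (not isolated)
Conditions: KOH (0.2 M), MeOH/THF (1:1), 0 → 45 °C
Reagents that add atoms: none
Why: Base forms the enolate of the CH2 between ring D and its carbonyl; its carbon (C2) attacks the second ketone (C3) across the ring, and E1cB loss of water from adduct 27 gives the 2-aryl-3-alkylindenone. The closest known reactions are the base-mediated cyclisation of 1,2-diacylbenzenes to indenones and transannular aldol reactions of macrocyclic diketones. The five-membered ring closes in the 5-(enolendo)-exo-trig mode; the eight-membered ring is not closed directly but is what is left of the eleven-membered ring once C2–C3 exists. No stereocentre is created, since C2 and C3 end as sp2 carbons. Cm epimerises through the enolate of 26 and the dienolate of 28 and should settle with ring E on the outer face, turned away from ring D, which is the configuration drawn. The selectivity needed is between the two enolates: only the CH2 enolate gives an adduct that can dehydrate into conjugation with the remaining carbonyl, while the adduct of the methine enolate has no α-hydrogen left and reverts. The ortho placement of the two acyl groups on ring B keeps the reacting carbons within bonding distance in every conformer of the ring. Moving the double bond towards Cm would force ring C into the indenone plane and is not expected.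

Step 20
Reactants: 28 indenone
Product: 29 (1R)-indenol (Cm (S), furan (2R,3R))
Conditions: (S)-2-methyl-CBS-oxazaborolidine (20 mol %), catecholborane, toluene, −78 °C
Reagents that add atoms: none
Why: Corey–Bakshi–Shibata 1,2-reduction; the carbonyl lies far from the stereocentres, so the catalyst antipode should decide the carbinol configuration. The C1 epimer, if formed, is a diastereomer that can be separated and oxidised back to 28.

Step 21
Reactants: 29 (1R)-indenol
Product: 31 trans-indanone ((2R,3S); Cm (R), furan (2R,3R)), via enol 30 (not isolated)
Conditions: TBD (1,5,7-triazabicyclo[4.4.0]dec-5-ene, 10 mol %), toluene, 60 °C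
Reagents that add atoms: none
Why: Base-catalysed 1,3-proton shift of a 1-indenol to the 1-indanone: the guanidine takes the carbinol hydrogen and the tight ion pair returns it to C3 on the same face, so C3 is set from C1. The transfer runs beneath the five-membered ring, away from rings C and D, on the face a catalyst surface could not reach. The enol 30 then ketonises and C2 equilibrates under the base to the 2,3-trans arrangement.

Step 22
Reactants: 31 trans-indanone
Product: 32 indan-1-ol (both C1 epimers; C2 (R), C3 (S))
Conditions: NaBH4, MeOH/THF, 0 °C
Reagents that add atoms: none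
Why: Hydride reduction of the ketone; both carbinol epimers are usable because step 23 passes through one cation.

Step 23
Reactants: 32 indanol; 33 anisole
Product: 34 stenophyllol B octamethyl ether ((1S,2S,3R); Cm (R); furan (2R,3R))
Conditions: anisole/CH2Cl2 (1:1), TFA (2 equiv), −20 → 0 °C
Reagents that add atoms: none
Why: Friedel–Crafts arylation: acid ionises the indanol to a benzylic cation stabilised by the ortho and para OMe groups of ring B, and anisole attacks through its para position from the face anti to ring D, which is also the outer face of the tub. The large excess of anisole should outrun attack by ring E, and the acid is too weak to open the dihydrofuran.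

Step 24
Reactants: 34 octamethyl ether
Product: 35 stenophyllol B
Conditions: BBr3 (16 equiv), CH2Cl2, −78 → 25 °C; then MeOH, H2O
Reagents that add atoms: none
Why: Cleavage of eight aryl methyl ethers with BBr3; the trans-dihydrofuran is the thermodynamic isomer, so reversible opening at furan C2 under the Lewis acid should not change it.

## Compound list

1 | 3,5-dimethoxybenzyl alcohol | COc1cc(CO)cc(OC)c1 | starting material
2 | (2-bromo-3,5-dimethoxyphenyl)methanol | OCc1cc(OC)cc(OC)c1Br | intermediate
3 | [(2-bromo-3,5-dimethoxyphenyl)methoxy](tert-butyl)diphenylsilane | CC(C)(C)[Si](OCc1cc(OC)cc(OC)c1Br)(c1ccccc1)c1ccccc1 | intermediate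
4 | 2-bromo-3,5-dimethoxybenzaldehyde | O=Cc1cc(OC)cc(OC)c1Br | starting material
5 | [2-({[tert-butyl(diphenyl)silyl]oxy}methyl)-4,6-dimethoxyphenyl]lithium (not isolated) | CC(C)(C)[Si](OCc1cc(OC)cc(OC)c1[Li])(c1ccccc1)c1ccccc1 | intermediate
6 | (2-bromo-3,5-dimethoxyphenyl)[2-({[tert-butyl(diphenyl)silyl]oxy}methyl)-4,6-dimethoxyphenyl]methanol, racemic | CC(C)(C)[Si](OCc1cc(OC)cc(OC)c1C(O)c1cc(OC)cc(OC)c1Br)(c1ccccc1)c1ccccc1 | intermediate
7 | (2-bromo-3,5-dimethoxyphenyl)[2-({[tert-butyl(diphenyl)silyl]oxy}methyl)-4,6-dimethoxyphenyl]methanone | CC(C)(C)[Si](OCc1cc(OC)cc(OC)c1C(=O)c1cc(OC)cc(OC)c1Br)(c1ccccc1)c1ccccc1 | intermediate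
8 | (2-bromo-3,5-dimethoxyphenyl)[2-({[tert-butyl(diphenyl)silyl]oxy}methyl)-6-hydroxy-4-methoxyphenyl]methanone | CC(C)(C)[Si](OCc1cc(OC)cc(O)c1C(=O)c1cc(OC)cc(OC)c1Br)(c1ccccc1)c1ccccc1 | intermediate
9 | 4-methoxybenzyl chloride | COc1ccc(CCl)cc1 | starting material
10 | (2-bromo-3,5-dimethoxyphenyl){2-({[tert-butyl(diphenyl)silyl]oxy}methyl)-4-methoxy-6-[(4-methoxybenzyl)oxy]phenyl}methanone | CC(C)(C)[Si](OCc1cc(OC)cc(OCc2ccc(OC)cc2)c1C(=O)c1cc(OC)cc(OC)c1Br)(c1ccccc1)c1ccccc1 | intermediate
11 | hydrazone of 10 (E/Z mixture) | CC(C)(C)[Si](OCc1cc(OC)cc(OCc2ccc(OC)cc2)c1C(=NN)c1cc(OC)cc(OC)c1Br)(c1ccccc1)c1ccccc1 | intermediate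
12 | diaryldiazomethane from 11 (not isolated) | CC(C)(C)[Si](OCc1cc(OC)cc(OCc2ccc(OC)cc2)c1C(=[N+]=[N-])c1cc(OC)cc(OC)c1Br)(c1ccccc1)c1ccccc1 | intermediate
13 | tert-butyl{[(2S,3S)-3-(2-bromo-3,5-dimethoxyphenyl)-6-methoxy-2-(4-methoxyphenyl)-2,3-dihydro-1-benzofuran-4-yl]methoxy}diphenylsilane (cis) | CC(C)(C)[Si](c1ccccc1)(c1ccccc1)OCc2cc(OC)cc3c2[C@H]([C@@H](c4ccc(OC)cc4)O3)c5cc(OC)cc(OC)c5Br | intermediate
14 | tert-butyl{[(2R,3S)-3-(2-bromo-3,5-dimethoxyphenyl)-6-methoxy-2-(4-methoxyphenyl)-2,3-dihydro-1-benzofuran-4-yl]methoxy}diphenylsilane (trans) | CC(C)(C)[Si](c1ccccc1)(c1ccccc1)OCc2cc(OC)cc3c2[C@H]([C@H](c4ccc(OC)cc4)O3)c5cc(OC)cc(OC)c5Br | intermediate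
15 | methyl 3,5-dimethoxybenzoate | COC(=O)c1cc(OC)cc(OC)c1 | starting material
16 | methyl 2-formyl-3,5-dimethoxybenzoate | COC(=O)c1cc(OC)cc(OC)c1C=O | intermediate
17 | methyl 2-(dimethoxymethyl)-3,5-dimethoxybenzoate | COC(=O)c1cc(OC)cc(OC)c1C(OC)OC | intermediate
18 | 2-(dimethoxymethyl)-N,3,5-trimethoxy-N-methylbenzamide | CON(C)C(=O)c1cc(OC)cc(OC)c1C(OC)OC | intermediate
19 | 4-methoxybenzylmagnesium chloride (not isolated) | COc1ccc(C[Mg]Cl)cc1 | intermediate
20 | 1-[2-(dimethoxymethyl)-3,5-dimethoxyphenyl]-2-(4-methoxyphenyl)ethan-1-one | COc1ccc(CC(=O)c2cc(OC)cc(OC)c2C(OC)OC)cc1 | intermediate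
21 | α-arylated ketone: 20 carrying on its CH the ring C of 14 in place of bromine; furan (2R,3R), both epimers at Cm | CC(C)(C)[Si](c1ccccc1)(c1ccccc1)OCc2cc(OC)cc3c2[C@H]([C@H](c4ccc(OC)cc4)O3)c5cc(OC)cc(OC)c5C(c6ccc(OC)cc6)C(=O)c7cc(OC)cc(OC)c7C(OC)OC | intermediate
22 | aldehyde alcohol from 21 (CH2OH on ring D, CHO on ring B); furan (2R,3R), both epimers at Cm | OCc2cc(OC)cc3c2[C@H]([C@H](c4ccc(OC)cc4)O3)c5cc(OC)cc(OC)c5C(c6ccc(OC)cc6)C(=O)c7cc(OC)cc(OC)c7C=O | intermediate
23 | benzylic bromide aldehyde (CH2Br on ring D, CHO on ring B); furan (2R,3R), both epimers at Cm | BrCc2cc(OC)cc3c2[C@H]([C@H](c4ccc(OC)cc4)O3)c5cc(OC)cc(OC)c5C(c6ccc(OC)cc6)C(=O)c7cc(OC)cc(OC)c7C=O | intermediate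
24 | benzylchromium dichloride from 23 (not isolated) | Cl[Cr](Cl)Cc2cc(OC)cc3c2[C@H]([C@H](c4ccc(OC)cc4)O3)c5cc(OC)cc(OC)c5C(c6ccc(OC)cc6)C(=O)c7cc(OC)cc(OC)c7C=O | intermediate
25 | eleven-membered ketol; furan (2R,3R), both epimers at the carbinol and at Cm | OC1Cc2cc(OC)cc3c2[C@H]([C@H](c4ccc(OC)cc4)O3)c5cc(OC)cc(OC)c5C(c6ccc(OC)cc6)C(=O)c7cc(OC)cc(OC)c71 | intermediate
26 | eleven-membered diketone; Cm (R) as drawn (its Cm epimer accompanies it), furan (2R,3R) | O=C1Cc2cc(OC)cc3c2[C@H]([C@H](c4ccc(OC)cc4)O3)c5cc(OC)cc(OC)c5[C@@H](c6ccc(OC)cc6)C(=O)c7cc(OC)cc(OC)c71 | intermediate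
27 | transannular aldol adduct, 3-hydroxyindan-1-one with the eight-membered ring closed (not isolated; C2, C3 and Cm unassigned) | O=C1C2C(O)(c3cc(OC)cc(OC)c31)C(c4ccc(OC)cc4)c5c(OC)cc(OC)cc5[C@@H]6c7c2cc(OC)cc7O[C@H]6c8ccc(OC)cc8 | intermediate
28 | indenone with both carbocycles closed, heptamethyl ether; Cm (S), furan (2R,3R) | O=C1C2=C(c3cc(OC)cc(OC)c31)[C@H](c4ccc(OC)cc4)c5c(OC)cc(OC)cc5[C@@H]6c7c2cc(OC)cc7O[C@H]6c8ccc(OC)cc8 | intermediate
29 | (1R)-indenol from 28; Cm (S), furan (2R,3R) | O[C@@H]1C2=C(c3cc(OC)cc(OC)c31)[C@H](c4ccc(OC)cc4)c5c(OC)cc(OC)cc5[C@@H]6c7c2cc(OC)cc7O[C@H]6c8ccc(OC)cc8 | intermediate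
30 | enol of 31 (C1=C2, hydroxyl on C1; C3 (R)) (not isolated) | OC=2c3c(OC)cc(OC)cc3[C@H]3[C@H](c4ccc(OC)cc4)c4c(OC)cc(OC)cc4[C@@H]4c5c(cc(OC)cc5C=23)O[C@H]4c2ccc(OC)cc2 | intermediate
31 | trans-indanone; (2R,3S), Cm (R), furan (2R,3R) | O=C2c3c(OC)cc(OC)cc3[C@H]3[C@H](c4ccc(OC)cc4)c4c(OC)cc(OC)cc4[C@@H]4c5c(cc(OC)cc5[C@H]23)O[C@H]4c2ccc(OC)cc2 | intermediate
32 | indan-1-ol, both C1 epimers; C2 (R), C3 (S), Cm (R), furan (2R,3R) | OC2c3c(OC)cc(OC)cc3[C@H]3[C@H](c4ccc(OC)cc4)c4c(OC)cc(OC)cc4[C@@H]4c5c(cc(OC)cc5[C@H]23)O[C@H]4c2ccc(OC)cc2 | intermediate
33 | anisole | COc1ccccc1 | starting material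
34 | stenophyllol B octamethyl ether; (1S,2S,3R), Cm (R), furan (2R,3R) | COc1ccc([C@H]2c3c(OC)cc(OC)cc3[C@H]3[C@H](c4ccc(OC)cc4)c4c(OC)cc(OC)cc4[C@@H]4c5c(cc(OC)cc5[C@H]23)O[C@H]4c2ccc(OC)cc2)cc1 | intermediate
35 | stenophyllol B | Oc1ccc([C@H]2c3c(O)cc(O)cc3[C@H]3[C@H](c4ccc(O)cc4)c4c(O)cc(O)cc4[C@@H]4c5c(cc(O)cc5[C@H]23)O[C@H]4c2ccc(O)cc2)cc1 | target

## Step count and least certain steps

Total: 24 steps. Longest linear sequence: 20 steps (steps 1–9, then 14–24); the ring B branch (steps 10–13) has 4 steps.

Step 19 (key step). Most likely failure: the equilibrating aldol does not drain to the indenone, because the unproductive adduct of the methine enolate or an O-closed hemiketal holds the material, or because hydroxide attacks a hindered aryl ketone before dehydration. Fallback, from 26 back to 28: kinetic deprotonation at the CH2 ketone with LiHMDS and TMSCl at −78 °C gives the trimethylsilyl enol ether F1. TiCl4 at −78 °C then closes the ring by a transannular Mukaiyama aldol reaction to the adduct 27, now isolated, and a separate dehydration with Burgess reagent gives 28. This fixes the regiochemistry before the C–C bond forms and avoids equilibrating base.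

Step 17. Most likely failure: intermolecular coupling (Wurtz-type dimer or oligomers) or simple reduction of the benzylic bromide outruns ring closure, since the aldehyde is crowded by two ortho groups. Fallback, from 23 back to 26: PPh3 converts 23 into the phosphonium bromide F2. An intramolecular Wittig reaction (K2CO3, 18-crown-6, CH2Cl2, high dilution) closes the ring as the cyclic (Z)-stilbene F3. Wacker oxidation (PdCl2, CuCl, O2, DMF/H2O) then gives 26; water should attack the alkene carbon on the more electron-rich ring B, which places the carbonyl where it is needed.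

Step 21 (with step 20). Most likely failure: loss of stereospecificity, if the ion pair separates and the proton returns to C3 from the open outer face, or poor facial control in step 20. Fallback, from 28 back to 31: the antipodal oxazaborolidine gives the (1S)-indenol F4, whose hydroxyl lies on the inner face. Hydroxyl-directed hydrogenation with [Ir(cod)(PCy3)(py)]PF6 and H2 delivers both hydrogens syn to it, giving the indanol F5. Dess–Martin oxidation gives the cis-indanone F6, and DBU epimerises C2 to 31.

Step 8 (with step 7). Most likely failure: slow condensation at the tri-ortho-substituted ketone, azine formation from the diazo compound, or eroded enantioselectivity in the insertion because the carbene is flanked by three ortho groups. Fallback, from 8 back to 14: three equivalents of 19 add to the ketone of 8 to give the tertiary carbinol F7. TsOH in toluene dehydrates it and closes the phenol onto the 4-methoxybenzylic cation, giving the racemic trans-dihydrobenzofuran F8. Preparative chromatography on a chiral stationary phase then gives 14.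

Step 14. Most likely failure: slow coupling at the doubly ortho-substituted bromide, so that hydrodebromination of 14 takes over. Fallback, from 18 (with 14) back to 21: MeMgBr converts 18 into the methyl ketone F9. Its less hindered enolate is arylated with 14 under the same palladium conditions to the benzyl ketone F10, and a second α-arylation with unhindered 4-bromoanisole installs ring E and gives 21.

## Further compounds

F1 | step 19 | trimethylsilyl enol ether of 26 at the CH2 ketone | C[Si](C)(C)OC1=Cc2cc(OC)cc3c2[C@H]([C@H](c4ccc(OC)cc4)O3)c5cc(OC)cc(OC)c5[C@@H](c6ccc(OC)cc6)C(=O)c7cc(OC)cc(OC)c71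
F2 | step 17 | benzylic triphenylphosphonium bromide from 23 | [Br-].c1ccccc1[P+](c1ccccc1)(c1ccccc1)Cc2cc(OC)cc3c2[C@H]([C@H](c4ccc(OC)cc4)O3)c5cc(OC)cc(OC)c5C(c6ccc(OC)cc6)C(=O)c7cc(OC)cc(OC)c7C=O
F3 | step 17 | eleven-membered cyclic stilbene ketone, (Z) as fixed by the ring | C1=Cc2cc(OC)cc3c2[C@H]([C@H](c4ccc(OC)cc4)O3)c5cc(OC)cc(OC)c5C(c6ccc(OC)cc6)C(=O)c7cc(OC)cc(OC)c71
F4 | step 21 | (1S)-indenol, C1 epimer of 29 | O[C@H]1C2=C(c3cc(OC)cc(OC)c31)[C@H](c4ccc(OC)cc4)c5c(OC)cc(OC)cc5[C@@H]6c7c2cc(OC)cc7O[C@H]6c8ccc(OC)cc8
F5 | step 21 | (1S,2S,3S)-indan-1-ol from directed hydrogenation | O[C@@H]2c3c(OC)cc(OC)cc3[C@H]3[C@H](c4ccc(OC)cc4)c4c(OC)cc(OC)cc4[C@@H]4c5c(cc(OC)cc5[C@@H]23)O[C@H]4c2ccc(OC)cc2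
F6 | step 21 | cis-indanone (2S,3S), C2 epimer of 31 | O=C2c3c(OC)cc(OC)cc3[C@H]3[C@H](c4ccc(OC)cc4)c4c(OC)cc(OC)cc4[C@@H]4c5c(cc(OC)cc5[C@@H]23)O[C@H]4c2ccc(OC)cc2
F7 | step 8 | 1-(2-bromo-3,5-dimethoxyphenyl)-1-[2-({[tert-butyl(diphenyl)silyl]oxy}methyl)-6-hydroxy-4-methoxyphenyl]-2-(4-methoxyphenyl)ethan-1-ol, racemic | COc1ccc(CC(O)(c2cc(OC)cc(OC)c2Br)c2c(O)cc(OC)cc2CO[Si](c2ccccc2)(c2ccccc2)C(C)(C)C)cc1
F8 | step 8 | racemic trans-dihydrobenzofuran (racemate of 14; relative configuration shown) | CC(C)(C)[Si](c1ccccc1)(c1ccccc1)OCc2cc(OC)cc3c2[C@H]([C@H](c4ccc(OC)cc4)O3)c5cc(OC)cc(OC)c5Br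
F9 | step 14 | 1-[2-(dimethoxymethyl)-3,5-dimethoxyphenyl]ethan-1-one | CC(=O)c1cc(OC)cc(OC)c1C(OC)OC
F10 | step 14 | benzyl ketone: F9 arylated on its methyl group by ring C of 14; furan (2R,3R) | CC(C)(C)[Si](c1ccccc1)(c1ccccc1)OCc2cc(OC)cc3c2[C@H]([C@H](c4ccc(OC)cc4)O3)c5cc(OC)cc(OC)c5CC(=O)c7cc(OC)cc(OC)c7C(OC)OC
A1 | alternative 1 | 5-(dimethoxymethyl)-4-(3,5-dimethoxyphenyl)-1-ethoxy-3-(4-methoxyphenyl)hepta-1,6-diyne, configuration as in the SMILES | COc1ccc(cc1)[C@@H](C#COCC)[C@@H](c1cc(OC)cc(OC)c1)[C@@H](C#C)C(OC)OC
A2 | alternative 1 | ethoxyethyne | C#COCC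
A3 | alternative 1 | all-trans indane with ring B as its diethyl ether | COc1ccc([C@H]2c3c(OCC)cc(OCC)cc3[C@@H](C(OC)OC)[C@@H]2c4cc(OC)cc(OC)c4)cc1
A4 | alternative 2 | (2R)-5-(benzyloxy)-7-methoxy-2-(4-methoxyphenyl)chroman-4-one | COc1ccc(cc1)[C@H]1CC(=O)c2c(OCc3ccccc3)cc(OC)cc2O1
A5 | alternative 2 | methyl (2R,3R)-4-(benzyloxy)-6-methoxy-2-(4-methoxyphenyl)-2,3-dihydro-1-benzofuran-3-carboxylate | COC(=O)[C@@H]1c2c(OCc3ccccc3)cc(OC)cc2O[C@H]1c4ccc(OC)cc4
A6 | alternative 3 | six-membered β-keto ester fused to ring D and to the indane (ester-bearing carbon unassigned) | COc1ccc([C@H]2c3c(OC)cc(OC)cc3[C@H]3C(=O)C(C(=O)OC)c5c(OC)cc(OC)cc5[C@H]23)cc1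
A7 | alternative 3 | 3,5-dimethoxybenzyne | C1#CC(OC)=CC(OC)=C1
A8 | alternative 3 | eight-membered keto ester with ring C in place | COc1ccc([C@H]2c3c(OC)cc(OC)cc3[C@H]3C(=O)c4c(OC)cc(OC)cc4[C@@H](C(=O)OC)c5c(OC)cc(OC)cc5[C@H]23)cc1
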